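## Retrosynthetic overview

1. The target comes from a drim-7-ene-3,6,11-triol by C11 aryl ether formation, invertive acetylation at C6 and oxidation at C3; the triol comes from hydride reduction of a 3-hydroxy-7-en-6-one 11-ester.
2. Key disconnection C3–C4 (ring A closed last): SmI2 reductive coupling of a C3 aldehyde, as its ketyl (a carbonyl carbon of reversed polarity), with the β-carbon of a C5-isopropylidene C6-ketone. Two acceptor carbons are joined, giving the 1,4-related C3/C6 oxygens and the gem-dimethyl carbon that a polarity-normal annulation would place wrongly.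
3. The isopropylidene ketone comes from acetone aldol/dehydration on the enolate formed by conjugate methylation (quaternary C10) of a ring B cyclohexenone.
4. Ring B is formed first, by an organocatalytic Robinson-type annulation of (E)-pent-3-en-2-one with an acetal-bearing β-keto ester. Its one catalyst-set methyl stereocentre (C8, later sp2) relays to C10, C5 and C6.

Assumption: 9-amino-9-deoxy-epi-quinidine gives the (S) Michael centre drawn in 5/6; if it gives the antipode, the quinine-derived pseudoenantiomer is used.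

Numbering note: bicyclic compounds carry drimane numbering (C3 ring A carbinol/ketone carbon, C4 gem-dimethyl carbon, C5/C10 ring fusion, C6, C7=C8, C9 bearing C11). The target is (5S,6R,9R,10S): H5 trans to the C10 methyl, C11 cis to it, acetate trans to it.

## Route

Step 1
Reactants: 1 methyl 4,4-dimethoxybutanoate; 2 ethyl acetate
Product: 3 ethyl 6,6-dimethoxy-3-oxohexanoate
Conditions: 2 (2.2 equiv), LiN(i-Pr)2 (2.2 equiv), THF, −78 °C; then 1, −78 → 0 °C; aqueous work-up
Reagents that add atoms: none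
Why: Crossed Claisen condensation of the lithium enolate of ethyl acetate with the non-enolisable-side methyl ester gives the β-keto ester, and no stereocentre is formed.

Step 2
Reactants: 3 ethyl 6,6-dimethoxy-3-oxohexanoate; 4 (E)-pent-3-en-2-one
Product: 6 ethyl (1R,6S)-2-(3,3-dimethoxypropyl)-6-methyl-4-oxocyclohex-2-ene-1-carboxylate, via Michael adduct 5 (not isolated)
Conditions: 9-amino-9-deoxy-epi-quinidine (20 mol %), 2-FC6H4CO2H (40 mol %), 4 Å MS, toluene, 25 → 60 °C
Reagents that add atoms: none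
Why: Organocatalytic Robinson-type annulation (iminium-activated Michael addition, then enamine aldol condensation of the methyl ketone onto the β-keto ester carbonyl) in which the catalyst sets the methyl-bearing centre (6S) and the epimerisable C1 settles trans to it.

Step 3
Reactants: 6 ethyl (1R,6S)-2-(3,3-dimethoxypropyl)-6-methyl-4-oxocyclohex-2-ene-1-carboxylate
Product: 8 ethyl (1R,2R,6S)-2-(3,3-dimethoxypropyl)-3-(2-hydroxypropan-2-yl)-2,6-dimethyl-4-oxocyclohexane-1-carboxylate (C3 epimers), via lithium enolate 7 (not isolated)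
Conditions: MeLi, CuI, Et2O, 0 °C (gives Me2CuLi); 6, −78 → −30 °C; then ZnCl2, acetone, −78 °C
Reagents that add atoms: Me2CuLi (lithium dimethylcuprate), [Li+].C[Cu-]C; acetone, CC(C)=O
Why: Gilman conjugate addition with axial attack anti to the ring methyl (trans-3,5 rule) sets the quaternary centre (future C10, methyl cis to the ester), and the regiodefined enolate is trapped by aldol addition to acetone at the future C5.

Step 4
Reactants: 8 ethyl (1R,2R,6S)-2-(3,3-dimethoxypropyl)-3-(2-hydroxypropan-2-yl)-2,6-dimethyl-4-oxocyclohexane-1-carboxylate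
Product: 9 ethyl (1R,2S,6S)-2,6-dimethyl-4-oxo-2-(3-oxopropyl)-3-(propan-2-ylidene)cyclohexane-1-carboxylate
Conditions: TsOH·H2O (20 mol %), acetone–H2O (10:1), 45 °C
Reagents that add atoms: water, O
Why: Acid-catalysed E1 dehydration of the tertiary aldol to the conjugated isopropylidene ketone with concurrent acetal hydrolysis, the aldol centre becoming sp2 and the other three stereocentres untouched.

Step 5
Reactants: 9 ethyl (1R,2S,6S)-2,6-dimethyl-4-oxo-2-(3-oxopropyl)-3-(propan-2-ylidene)cyclohexane-1-carboxylate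
Product: 11 ethyl (3R,5S,8S,9R,10R)-3-hydroxy-6-oxodriman-11-oate, via samarium enolate 10 (not isolated)
Conditions: SmI2 (2.5 equiv), t-BuOH (3 equiv), THF (0.01 M), −78 → 0 °C
Reagents that add atoms: none
Why: SmI2 ketyl–olefin (reductive aldehyde–enone) cyclisation in which the C3 ketyl, a carbonyl carbon of reversed polarity, bonds to the enone β-carbon C4 and so closes ring A and creates the gem-dimethyl carbon, axial protonation of the resulting enolate anti to the angular methyl giving the trans ring fusion (5S), while the C3 carbinol (drawn equatorial) is oxidised later and its configuration is inconsequential.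

Step 6
Reactants: 11 ethyl (3R,5S,8S,9R,10R)-3-hydroxy-6-oxodriman-11-oate
Product: 13 ethyl (3R,5S,9R,10R)-3-hydroxy-6-oxodrim-7-en-11-oate, via bis-silyl enol ether 12 (not isolated)
Conditions: LiN(i-Pr)2 (2.3 equiv), Me3SiCl, THF, −78 °C; then Pd(OAc)2 (1.1 equiv), MeCN, 25 °C; dilute aqueous acid work-up
Reagents that add atoms: none
Why: Saegusa–Ito dehydrogenation, in which kinetic enolisation occurs toward C7 (C5 is flanked by two quaternary carbons) and β-hydride elimination from C8 gives the 7-en-6-one, erasing the relay stereocentre C8 without touching C5, C9 or C10.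

Step 7
Reactants: 13 ethyl (3R,5S,9R,10R)-3-hydroxy-6-oxodrim-7-en-11-oate
Product: 14 (3R,5S,6S,9R,10S)-drim-7-ene-3,6,11-triol
Conditions: i-Bu2AlH (7 equiv), CH2Cl2, −78 → −20 °C; aqueous work-up
Reagents that add atoms: none
Why: Non-basic hydride reduction (ester to primary alcohol, 1,2-reduction of the enone) with hydride delivered to C6 from the face opposite the axial C10 and C4 methyls, giving the axial 6-alcohol (6S) that step 9 inverts.

Step 8
Reactants: 14 (3R,5S,6S,9R,10S)-drim-7-ene-3,6,11-triol; 15 umbelliferone (7-hydroxy-2H-chromen-2-one)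
Product: 16 (3R,5S,6S,9R,10S)-11-[(2-oxo-2H-chromen-7-yl)oxy]drim-7-ene-3,6-diol
Conditions: 15 (1.05 equiv), PPh3, DIAD, THF, 0 °C
Reagents that add atoms: none
Why: Mitsunobu etherification, selective for the primary C11 alcohol over the two hindered secondary alcohols, with no stereocentre involved.

Step 9
Reactants: 16 (3R,5S,6S,9R,10S)-11-[(2-oxo-2H-chromen-7-yl)oxy]drim-7-ene-3,6-diol
Product: 17 (3R,5S,6R,9R,10S)-3-hydroxy-11-[(2-oxo-2H-chromen-7-yl)oxy]drim-7-en-6-yl acetate
Conditions: AcOH, PPh3, DIAD, toluene, 0 → 25 °C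
Reagents that add atoms: acetic acid, CC(=O)O
Why: Mitsunobu esterification with SN2 inversion at the activated allylic C6 turns the axial alcohol into the equatorial acetate (6R), the C3 hydroxyl next to the quaternary C4 being inert to displacement.

Step 10
Reactants: 17 (3R,5S,6R,9R,10S)-3-hydroxy-11-[(2-oxo-2H-chromen-7-yl)oxy]drim-7-en-6-yl acetate
Product: 18 (5S,6R,9R,10S)-3-oxo-11-[(2-oxo-2H-chromen-7-yl)oxy]drim-7-en-6-yl acetate
Conditions: Dess–Martin periodinane, CH2Cl2, 0 → 25 °C
Reagents that add atoms: none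
Why: Dess–Martin oxidation of the remaining secondary alcohol to the C3 ketone under neutral conditions that leave the allylic acetate, the coumarin and all stereocentres intact.

## Compound list

1 | methyl 4,4-dimethoxybutanoate | COC(=O)CCC(OC)OC | starting material
2 | ethyl acetate | CCOC(C)=O | starting material
3 | ethyl 6,6-dimethoxy-3-oxohexanoate | CCOC(=O)CC(=O)CCC(OC)OC | intermediate
4 | (E)-pent-3-en-2-one | C/C=C/C(C)=O | starting material
5 | ethyl (3S)-2-(4,4-dimethoxybutanoyl)-3-methyl-5-oxohexanoate (C2 epimers) | CCOC(=O)C(C(=O)CCC(OC)OC)[C@@H](C)CC(C)=O | intermediate (not isolated)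
6 | ethyl (1R,6S)-2-(3,3-dimethoxypropyl)-6-methyl-4-oxocyclohex-2-ene-1-carboxylate | CCOC(=O)[C@@H]1[C@@H](C)CC(=O)C=C1CCC(OC)OC | intermediate
7 | lithium (3R,4R,5S)-3-(3,3-dimethoxypropyl)-4-(ethoxycarbonyl)-3,5-dimethylcyclohex-1-en-1-olate | CCOC(=O)[C@@H]1[C@@H](C)CC(O[Li])=C[C@@]1(C)CCC(OC)OC | intermediate (not isolated)
8 | ethyl (1R,2R,6S)-2-(3,3-dimethoxypropyl)-3-(2-hydroxypropan-2-yl)-2,6-dimethyl-4-oxocyclohexane-1-carboxylate (C3 epimers) | CCOC(=O)[C@@H]1[C@@H](C)CC(=O)C(C(C)(C)O)[C@@]1(C)CCC(OC)OC | intermediate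
9 | ethyl (1R,2S,6S)-2,6-dimethyl-4-oxo-2-(3-oxopropyl)-3-(propan-2-ylidene)cyclohexane-1-carboxylate | CCOC(=O)[C@@H]1[C@@H](C)CC(=O)C(=C(C)C)[C@@]1(C)CCC=O | intermediate
10 | ethyl (8S,9R,10S)-3,6-bis[(diiodosamario)oxy]drim-5-en-11-oate (C3 alkoxide and C5=C6 enolate of trivalent samarium, C3 epimers) | CCOC(=O)[C@@H]1[C@@H](C)CC(O[Sm](I)I)=C2C(C)(C)C(O[Sm](I)I)CC[C@@]12C | intermediate (not isolated)
11 | ethyl (3R,5S,8S,9R,10R)-3-hydroxy-6-oxodriman-11-oate | O=C1C[C@H](C)[C@@H](C(=O)OCC)[C@]2(C)CC[C@@H](O)C(C)(C)[C@@H]12 | intermediate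
12 | ethyl (3R,5S,8S,9R,10R)-3,6-bis[(trimethylsilyl)oxy]drim-6-en-11-oate | C[Si](C)(C)OC1=C[C@H](C)[C@@H](C(=O)OCC)[C@]2(C)CC[C@@H](O[Si](C)(C)C)C(C)(C)[C@@H]12 | intermediate (not isolated)
13 | ethyl (3R,5S,9R,10R)-3-hydroxy-6-oxodrim-7-en-11-oate | O=C1C=C(C)[C@@H](C(=O)OCC)[C@]2(C)CC[C@@H](O)C(C)(C)[C@@H]12 | intermediate
14 | (3R,5S,6S,9R,10S)-drim-7-ene-3,6,11-triol | O[C@H]1C=C(C)[C@@H](CO)[C@]2(C)CC[C@@H](O)C(C)(C)[C@@H]12 | intermediate
15 | umbelliferone (7-hydroxy-2H-chromen-2-one) | Oc1ccc2ccc(=O)oc2c1 | starting material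
16 | (3R,5S,6S,9R,10S)-11-[(2-oxo-2H-chromen-7-yl)oxy]drim-7-ene-3,6-diol | O[C@H]1C=C(C)[C@@H](COc2ccc3ccc(=O)oc3c2)[C@]2(C)CC[C@@H](O)C(C)(C)[C@@H]12 | intermediate
17 | (3R,5S,6R,9R,10S)-3-hydroxy-11-[(2-oxo-2H-chromen-7-yl)oxy]drim-7-en-6-yl acetate | CC(=O)O[C@@H]1C=C(C)[C@@H](COc2ccc3ccc(=O)oc3c2)[C@]2(C)CC[C@@H](O)C(C)(C)[C@@H]12 | intermediate
18 | (5S,6R,9R,10S)-3-oxo-11-[(2-oxo-2H-chromen-7-yl)oxy]drim-7-en-6-yl acetate (CNP0140705.2) | CC(=O)O[C@@H]1C=C(C)[C@@H](COc2ccc3ccc(=O)oc3c2)[C@]2(C)CCC(=O)C(C)(C)[C@@H]12 | target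

## Step count and risks

Total step count: 10. Longest linear sequence: 10 steps (from 1 and 2).

Steps most likely to fail:

Step 5 (SmI2 ring closure). The acceptor is a tetrasubstituted enone with allylic 1,3-strain that may sit partly as its β,γ-isomer, and pinacol coupling or simple reduction can compete. The fallback sets out from 9 and comes back at 11. Compound 9 is heated with 3-benzyl-5-(2-hydroxyethyl)-4-methylthiazolium chloride (20 mol %) and DBU in toluene at 80 °C. The carbene-bound acyl anion of C3 adds to C4 in an intramolecular Stetter reaction; DBU keeps the enone isomers in equilibrium and the competing aldehyde–ketone benzoin is reversible. This gives the diketone ethyl (5S,8S,9R,10R)-3,6-dioxodriman-11-oate F1. NaBH4 in MeOH at −40 °C then reduces only the more accessible C3 ketone (axial attack, equatorial alcohol) to give 11.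

Step 3 (conjugate methylation/acetone aldol, with the dehydration of step 4). A ketone–ketone aldol at an enolate carbon next to a new quaternary centre may stall or revert. The fallback sets out from 6 and comes back at 9. The Me2CuLi addition is run with Me3SiCl to give the silyl enol ether ethyl (1R,2R,6S)-2-(3,3-dimethoxypropyl)-2,6-dimethyl-4-[(trimethylsilyl)oxy]cyclohex-3-ene-1-carboxylate F2. Palladium-catalysed α-alkenylation with 2-bromopropene (Pd2(dba)3, P(t-Bu)3, Bu3SnF, toluene, 80 °C) forms the C5–C4 bond by cross-coupling, giving ethyl (1R,2R,6S)-2-(3,3-dimethoxypropyl)-2,6-dimethyl-4-oxo-3-(prop-1-en-2-yl)cyclohexane-1-carboxylate F3. TsOH in wet acetone then hydrolyses the acetal and moves the double bond into conjugation to give 9.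

Step 9 (invertive acetylation at C6). The axial allylic alcohol is hindered, elimination to a diene or SN2′ attack can compete, and the free C3 hydroxyl may be acylated. The fallback sets out from 16 and comes back at 18. Dess–Martin periodinane oxidises both secondary alcohols to (5S,9R,10S)-11-[(2-oxo-2H-chromen-7-yl)oxy]drim-7-ene-3,6-dione F4. NaBH4 with CeCl3·7H2O in MeOH at −78 °C reduces only the enone carbonyl, giving the axial alcohol (5S,6S,9R,10S)-6-hydroxy-11-[(2-oxo-2H-chromen-7-yl)oxy]drim-7-en-3-one F5. Ionising acetolysis (AcOH, Sc(OTf)3 5 mol %, 25 °C) then goes through the C6–C8 allyl cation, which acetate captures from the open face under thermodynamic control to give the equatorial acetate 18 directly.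

## Further compounds

F1 | step 5 | ethyl (5S,8S,9R,10R)-3,6-dioxodriman-11-oate | O=C1C[C@H](C)[C@@H](C(=O)OCC)[C@]2(C)CCC(=O)C(C)(C)[C@@H]12
F2 | step 3 | ethyl (1R,2R,6S)-2-(3,3-dimethoxypropyl)-2,6-dimethyl-4-[(trimethylsilyl)oxy]cyclohex-3-ene-1-carboxylate | CCOC(=O)[C@@H]1[C@@H](C)CC(O[Si](C)(C)C)=C[C@@]1(C)CCC(OC)OC
F3 | step 3 | ethyl (1R,2R,6S)-2-(3,3-dimethoxypropyl)-2,6-dimethyl-4-oxo-3-(prop-1-en-2-yl)cyclohexane-1-carboxylate (C3 epimers) | CCOC(=O)[C@@H]1[C@@H](C)CC(=O)C(C(C)=C)[C@@]1(C)CCC(OC)OC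
F4 | step 9 | (5S,9R,10S)-11-[(2-oxo-2H-chromen-7-yl)oxy]drim-7-ene-3,6-dione | O=C1C=C(C)[C@@H](COc2ccc3ccc(=O)oc3c2)[C@]2(C)CCC(=O)C(C)(C)[C@@H]12
F5 | step 9 | (5S,6S,9R,10S)-6-hydroxy-11-[(2-oxo-2H-chromen-7-yl)oxy]drim-7-en-3-one | O[C@H]1C=C(C)[C@@H](COc2ccc3ccc(=O)oc3c2)[C@]2(C)CCC(=O)C(C)(C)[C@@H]12
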